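## Retrosynthetic overview

1. Positions follow the chromane core of the target (O1, C2, C3, C4, C4a, C5, C6, C7, C8, C8a). The last operations are ester cleavage and, before that, closure of the tetrahydropyran at O1–C8a by a cobalt-hydride HAT / radical–polar crossover hydroalkoxylation of an exocyclic methylene by the C2 tertiary carbinol.
2. The C2 carbinol comes from a chelation-controlled MeMgCl addition to an oxiranyl ketone; the exocyclic methylene comes from the ring ketone.
3. Key disconnection C3–C4: a photoredox radical coupling of the α-acyl radical from (S)-chloromethyl oxiranyl ketone with an exocyclic allylic alcohol. The same step moves the ring oxygen function (allylic alcohol to ketone) and sets C4a.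
4. The allylic alcohol comes from 2-methylcyclohex-2-enone: asymmetric Mukaiyama–Michael addition of the isobutyric acid bis-silyl ketene acetal (sets C6), trans enolate alkylation with methyl bromoacetate (sets C5), Wittig methylenation, SeO2 allylic hydroxylation.
5. Ring order: the carbocycle (bought as the enone) and the oxirane (bought as the glycidate) are carried through; the tetrahydropyran is formed last.

## Route

Step 1
Reactants: 1 2-methylpropanoic acid (isobutyric acid)
Product: 3 [(2-methylprop-1-ene-1,1-diyl)bis(oxy)]bis(trimethylsilane), via dilithium enediolate 2 (not isolated)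
Conditions: LiN(i-Pr)2 (2.2 equiv), THF, −78 → 0 °C; Me3SiCl (2.3 equiv), −78 °C → rt
Reagents that add atoms: chlorotrimethylsilane, C[Si](C)(C)Cl
Why: Double deprotonation of the acid and O,O-disilylation of the dianion gives the bis-silyl ketene acetal (standard silyl ketene acetal formation); no stereocentre is involved.

Step 2
Reactants: 3 [(2-methylprop-1-ene-1,1-diyl)bis(oxy)]bis(trimethylsilane); 4 2-methylcyclohex-2-en-1-one; 5 methyl 2-bromoacetate
Product: 9 benzyl 2-[(1S,2R)-2-(2-methoxy-2-oxoethyl)-2-methyl-3-oxocyclohexyl]-2-methylpropanoate, via bis-silyl Michael adduct 6 (not isolated), via dipotassium enolate carboxylate 7 (not isolated), via potassium carboxylate 8 (not isolated)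
Conditions: 3,3-diphenyl-1-(o-tolyl)tetrahydro-1H,3H-pyrrolo[1,2-c][1,3,2]oxazaborole·HNTf2 (20 mol %, whichever enantiomer leads to the 1S adduct 6), CH2Cl2, −40 °C; then KOt-Bu (2.2 equiv), THF, −78 °C; 5, −78 → −20 °C; then BnBr, DMF, 0 °C → rt
Reagents that add atoms: benzyl bromide, BrCc1ccccc1
Why: A chiral oxazaborolidinium Lewis acid mediates a catalytic asymmetric Mukaiyama–Michael addition that sets the future C6 under catalyst control, the potassium enolate released from the enol silane is C-alkylated by 5 anti to the bulky CMe2CO2K group so that the quaternary future C5 is set trans, and the hindered carboxylate is then O-benzylated.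

Step 3
Reactants: 9 benzyl 2-[(1S,2R)-2-(2-methoxy-2-oxoethyl)-2-methyl-3-oxocyclohexyl]-2-methylpropanoate
Product: 10 benzyl 2-[(1S,2R)-2-(2-methoxy-2-oxoethyl)-2-methyl-3-methylidenecyclohexyl]-2-methylpropanoate
Conditions: Ph3PCH3Br (3 equiv), KN(SiMe3)2 (2.8 equiv), toluene, 0 → 70 °C
Reagents that add atoms: methyltriphenylphosphonium bromide, C[P+](c1ccccc1)(c1ccccc1)c1ccccc1.[Br-]
Why: Wittig methylenation with the salt-free ylide converts the hindered ketone into the exocyclic alkene (future C4) without touching the neopentyl-type esters or the stereocentres.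

Step 4
Reactants: 10 benzyl 2-[(1S,2R)-2-(2-methoxy-2-oxoethyl)-2-methyl-3-methylidenecyclohexyl]-2-methylpropanoate
Product: 11 benzyl 2-[(1S,2R)-4-hydroxy-2-(2-methoxy-2-oxoethyl)-2-methyl-3-methylidenecyclohexyl]-2-methylpropanoate (both C-4 epimers)
Conditions: SeO2 (0.5 equiv), t-BuOOH (3 equiv), CH2Cl2, rt
Reagents that add atoms: selenium dioxide, O=[Se]=O; tert-butyl hydroperoxide, CC(C)(C)OO
Why: SeO2 allylic hydroxylation (ene reaction then [2,3]-sigmatropic shift) oxidises the only allylic CH2 (future C8a) and keeps the exocyclic alkene; the carbinol configuration is irrelevant because it is erased in step 6.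

Step 5
Reactants: 12 methyl (2S)-oxirane-2-carboxylate
Product: 13 2-chloro-1-[(2S)-oxiran-2-yl]ethan-1-one
Conditions: ICH2Cl (1.6 equiv), MeLi·LiBr (1.5 equiv), THF/Et2O, −78 °C; AcOH, −78 °C
Reagents that add atoms: chloroiodomethane, ClCI
Why: Chloromethyllithium carbenoid homologation of the ester stops at the chloromethyl ketone because the tetrahedral adduct is stable at −78 °C; the oxirane stereocentre (future oxirane C2) is not enolisable and is carried unchanged.

Step 6
Reactants: 11 benzyl 2-[(1S,2R)-4-hydroxy-2-(2-methoxy-2-oxoethyl)-2-methyl-3-methylidenecyclohexyl]-2-methylpropanoate; 13 2-chloro-1-[(2S)-oxiran-2-yl]ethan-1-one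
Product: 15 benzyl 2-[(1S,2R,3S)-2-(2-methoxy-2-oxoethyl)-2-methyl-4-oxo-3-{3-oxo-3-[(2S)-oxiran-2-yl]propyl}cyclohexyl]-2-methylpropanoate, via enol 14 (not isolated)
Conditions: 13 (1.5 equiv), fac-Ir(ppy)3 [tris(2-phenylpyridinato)iridium] (1 mol %), 2,6-lutidine (2 equiv), MeCN, blue LEDs (450 nm), rt; then Et3N (0.2 equiv), rt
Reagents that add atoms: none
Why: Proposed new method: the electrophilic α-acyl radical released from 13 by single-electron transfer from photoexcited Ir(ppy)3 adds to the terminal carbon of the electron-rich exocyclic alkene of 11 (C3–C4 bond), the tertiary β-hydroxy radical is oxidised by tetravalent iridium to the cation, which collapses by 1,2-hydride shift or proton loss to enol 14 and ketone 15 (redox-neutral radical–polar crossover), and ketonisation with axial protonation anti to the axial methyl plus amine equilibration places the side chain equatorial (sets C4a); the closest known reaction type is the photoredox alkylation of allylic alcohols with α-halocarbonyl compounds that gives β-functionalised ketones by radical addition and 1,2-H shift.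

Step 7
Reactants: 15 benzyl 2-[(1S,2R,3S)-2-(2-methoxy-2-oxoethyl)-2-methyl-4-oxo-3-{3-oxo-3-[(2S)-oxiran-2-yl]propyl}cyclohexyl]-2-methylpropanoate
Product: 16 benzyl 2-[(1S,2R,3S)-3-{(3R)-3-hydroxy-3-[(2S)-oxiran-2-yl]butyl}-2-(2-methoxy-2-oxoethyl)-2-methyl-4-oxocyclohexyl]-2-methylpropanoate
Conditions: MeMgCl (1.2 equiv), CH2Cl2/Et2O 4:1, −78 °C; aq. NH4Cl, −78 °C
Reagents that add atoms: methylmagnesium chloride, C[Mg]Cl
Why: Cram-chelate Grignard addition: magnesium bridges the ketone and oxirane oxygens and methyl attacks the face opposite the oxirane CH2, which gives the (3R) carbinol (future C2); the α-oxygenated ketone is far more electrophilic than the hindered ring ketone and the neopentyl-type esters.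

Step 8
Reactants: 16 benzyl 2-[(1S,2R,3S)-3-{(3R)-3-hydroxy-3-[(2S)-oxiran-2-yl]butyl}-2-(2-methoxy-2-oxoethyl)-2-methyl-4-oxocyclohexyl]-2-methylpropanoate
Product: 17 benzyl 2-[(1S,2S,3R)-3-{(3R)-3-hydroxy-3-[(2S)-oxiran-2-yl]butyl}-2-(2-methoxy-2-oxoethyl)-2-methyl-4-methylidenecyclohexyl]-2-methylpropanoate
Conditions: Cp2Ti(μ-CH2)(μ-Cl)AlMe2 (3 equiv), pyridine (0.2 equiv), THF/toluene, −40 → 0 °C; aq. NaOH
Reagents that add atoms: Tebbe reagent [Cp2Ti(μ-CH2)(μ-Cl)AlMe2], C[Al-]1(C)C[Ti]([Cl+]1)(C2C=CC=C2)C3C=CC=C3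
Why: Tebbe methylenation through the titanium methylidene converts the ketone faster than the esters and is non-basic, so the epoxy alcohol cannot undergo Payne rearrangement and the α-centre is not epimerised, the excess reagent covering the free carbinol (the changed ring descriptors reflect CIP priorities only).

Step 9
Reactants: 17 benzyl 2-[(1S,2S,3R)-3-{(3R)-3-hydroxy-3-[(2S)-oxiran-2-yl]butyl}-2-(2-methoxy-2-oxoethyl)-2-methyl-4-methylidenecyclohexyl]-2-methylpropanoate
Product: 18 benzyl 2-[(2R,4aS,5R,6S,8aS)-5-(2-methoxy-2-oxoethyl)-2,5,8a-trimethyl-2-[(2S)-oxiran-2-yl]octahydro-2H-chromen-6-yl]-2-methylpropanoate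
Conditions: Co(salen) [C36H52CoN2O2, (R,R)-N,N'-bis(3,5-di-tert-butylsalicylidene)-1,2-cyclohexanediaminocobalt, divalent cobalt] (3 mol %), N-fluoro-2,4,6-trimethylpyridinium triflate (1.3 equiv), PhSiH3 (1.2 equiv), PhCF3, 0 °C → rt
Reagents that add atoms: none
Why: Cobalt-hydride hydrogen atom transfer to the exocyclic methylene gives the tertiary C8a radical, which is oxidised (radical–polar crossover hydroalkoxylation) and captured by the tertiary carbinol from the equatorial face anti to the axial C5 methyl, so the trans-fused tetrahydropyran with axial C8a methyl is formed (sets C8a) under non-acidic conditions that spare the oxirane.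

Step 10
Reactants: 18 benzyl 2-[(2R,4aS,5R,6S,8aS)-5-(2-methoxy-2-oxoethyl)-2,5,8a-trimethyl-2-[(2S)-oxiran-2-yl]octahydro-2H-chromen-6-yl]-2-methylpropanoate
Product: 20 2-[(2R,4aS,5R,6S,8aS)-5-(carboxymethyl)-2,5,8a-trimethyl-2-[(2S)-oxiran-2-yl]octahydro-2H-chromen-6-yl]-2-methylpropanoic acid, via lithium carboxylate 19 (not isolated)
Conditions: LiOH·H2O (3 equiv), THF/H2O 3:1, rt; then Pd/C (10 wt %), H2 (1 atm), rt; filter; aq. NaH2PO4 to pH 4–5, 0 °C
Reagents that add atoms: lithium hydroxide, [Li+].[OH-]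
Why: Saponification removes the unhindered methyl ester and hydrogenolysis removes the benzyl ester of the hindered acid (cleavage at the benzylic C–O bond is insensitive to the neopentyl environment), both under conditions that leave the oxirane and all stereocentres untouched.

## Compound list

1 | 2-methylpropanoic acid (isobutyric acid) | CC(C)C(=O)O | starting material
2 | dilithium 2-methylprop-1-ene-1,1-bis(olate) | CC(C)=C(O[Li])O[Li] | intermediate
3 | [(2-methylprop-1-ene-1,1-diyl)bis(oxy)]bis(trimethylsilane) | CC(C)=C(O[Si](C)(C)C)O[Si](C)(C)C | intermediate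
4 | 2-methylcyclohex-2-en-1-one | CC1=CCCCC1=O | starting material
5 | methyl 2-bromoacetate | COC(=O)CBr | starting material
6 | trimethylsilyl 2-methyl-2-[(1S)-2-methyl-3-[(trimethylsilyl)oxy]cyclohex-2-en-1-yl]propanoate | CC(C)(C(=O)O[Si](C)(C)C)[C@H]1CCCC(O[Si](C)(C)C)=C1C | intermediate
7 | potassium 2-methyl-2-[(1S)-2-methyl-3-(potassiooxy)cyclohex-2-en-1-yl]propanoate | CC(C)(C(=O)O[K])[C@H]1CCCC(O[K])=C1C | intermediate
8 | potassium 2-[(1S,2R)-2-(2-methoxy-2-oxoethyl)-2-methyl-3-oxocyclohexyl]-2-methylpropanoate | CC(C)(C(=O)O[K])[C@H]1CCCC(=O)[C@]1(C)CC(=O)OC | intermediate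
9 | benzyl 2-[(1S,2R)-2-(2-methoxy-2-oxoethyl)-2-methyl-3-oxocyclohexyl]-2-methylpropanoate | CC(C)(C(=O)OCc1ccccc1)[C@H]1CCCC(=O)[C@]1(C)CC(=O)OC | intermediate
10 | benzyl 2-[(1S,2R)-2-(2-methoxy-2-oxoethyl)-2-methyl-3-methylidenecyclohexyl]-2-methylpropanoate | CC(C)(C(=O)OCc1ccccc1)[C@H]1CCCC(=C)[C@]1(C)CC(=O)OC | intermediate
11 | benzyl 2-[(1S,2R)-4-hydroxy-2-(2-methoxy-2-oxoethyl)-2-methyl-3-methylidenecyclohexyl]-2-methylpropanoate (both C-4 epimers) | CC(C)(C(=O)OCc1ccccc1)[C@H]1CCC(O)C(=C)[C@]1(C)CC(=O)OC | intermediate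
12 | methyl (2S)-oxirane-2-carboxylate | COC(=O)[C@@H]1CO1 | starting material
13 | 2-chloro-1-[(2S)-oxiran-2-yl]ethan-1-one | ClCC(=O)[C@@H]1CO1 | intermediate
14 | benzyl 2-[(1S,2R)-4-hydroxy-2-(2-methoxy-2-oxoethyl)-2-methyl-3-{3-oxo-3-[(2S)-oxiran-2-yl]propyl}cyclohex-3-en-1-yl]-2-methylpropanoate | CC(C)(C(=O)OCc1ccccc1)[C@H]1CCC(O)=C(CCC(=O)[C@@H]2CO2)[C@]1(C)CC(=O)OC | intermediate
15 | benzyl 2-[(1S,2R,3S)-2-(2-methoxy-2-oxoethyl)-2-methyl-4-oxo-3-{3-oxo-3-[(2S)-oxiran-2-yl]propyl}cyclohexyl]-2-methylpropanoate | CC(C)(C(=O)OCc1ccccc1)[C@H]1CCC(=O)[C@@H](CCC(=O)[C@@H]2CO2)[C@]1(C)CC(=O)OC | intermediate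
16 | benzyl 2-[(1S,2R,3S)-3-{(3R)-3-hydroxy-3-[(2S)-oxiran-2-yl]butyl}-2-(2-methoxy-2-oxoethyl)-2-methyl-4-oxocyclohexyl]-2-methylpropanoate | CC(C)(C(=O)OCc1ccccc1)[C@H]1CCC(=O)[C@@H](CC[C@@](C)(O)[C@@H]2CO2)[C@]1(C)CC(=O)OC | intermediate
17 | benzyl 2-[(1S,2S,3R)-3-{(3R)-3-hydroxy-3-[(2S)-oxiran-2-yl]butyl}-2-(2-methoxy-2-oxoethyl)-2-methyl-4-methylidenecyclohexyl]-2-methylpropanoate | CC(C)(C(=O)OCc1ccccc1)[C@H]1CCC(=C)[C@@H](CC[C@@](C)(O)[C@@H]2CO2)[C@]1(C)CC(=O)OC | intermediate
18 | benzyl 2-[(2R,4aS,5R,6S,8aS)-5-(2-methoxy-2-oxoethyl)-2,5,8a-trimethyl-2-[(2S)-oxiran-2-yl]octahydro-2H-chromen-6-yl]-2-methylpropanoate | CC(C)(C(=O)OCc1ccccc1)[C@H]1CC[C@]2(C)O[C@@](C)([C@@H]3CO3)CC[C@H]2[C@]1(C)CC(=O)OC | intermediate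
19 | lithium 2-[(2R,4aS,5R,6S,8aS)-6-[1-(benzyloxy)-2-methyl-1-oxopropan-2-yl]-2,5,8a-trimethyl-2-[(2S)-oxiran-2-yl]octahydro-2H-chromen-5-yl]acetate | CC(C)(C(=O)OCc1ccccc1)[C@H]1CC[C@]2(C)O[C@@](C)([C@@H]3CO3)CC[C@H]2[C@]1(C)CC(=O)O[Li] | intermediate
20 | 2-[(2R,4aS,5R,6S,8aS)-5-(carboxymethyl)-2,5,8a-trimethyl-2-[(2S)-oxiran-2-yl]octahydro-2H-chromen-6-yl]-2-methylpropanoic acid | CC(C)(C(=O)O)[C@H]1CC[C@]2(C)O[C@@](C)([C@@H]3CO3)CC[C@H]2[C@]1(C)CC(=O)O | target

## Step count and risks

Total step count: 10. Longest linear sequence: 9 steps (1, 2, 3, 4, 6, 7, 8, 9, 10); step 5 is the side branch.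

The three steps most likely to fail are steps 6, 2 and 9, in that order.

Step 6 is the least precedented. The cation formed after radical addition could be captured by the neighbouring methyl ester carbonyl (lactone formation) instead of collapsing to the ketone, and the oxiranyl ketone could be reduced by the excited photocatalyst. The fallback replaces the radical coupling by a polar conjugate addition and sets out from 11 and 13. Dess–Martin oxidation of 11 gives the exocyclic enone benzyl 2-[(1S,2R)-2-(2-methoxy-2-oxoethyl)-2-methyl-3-methylidene-4-oxocyclohexyl]-2-methylpropanoate F3. Zinc insertion into 13 (Zn, Me3SiCl, THF, 0 °C) gives the zinc enolate chloro{1-[(2S)-oxiran-2-yl]ethenolato}zinc F4. F4 adds 1,4 to F3 under CuBr·SMe2 catalysis (Reformatsky-type Michael addition), and protonation with Et3N equilibration comes back to the route at 15.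

Step 2 is uncertain on two counts: the enantioselectivity of the oxazaborolidinium-catalysed addition has to be extended to an α-methyl enone, and the alkylation builds a very congested quaternary centre in a three-stage one-pot sequence. The fallback is a classical resolution and sets out from 3, 4 and 5. The addition is run with achiral HNTf2 (1 mol %), the potassium enolate is alkylated with 5 as before, and the mixture is acidified instead of benzylated to give the racemic trans keto acid rac-2-[(1S*,2R*)-2-(2-methoxy-2-oxoethyl)-2-methyl-3-oxocyclohexyl]-2-methylpropanoic acid F1. Crystallisation with 1-phenylethanamine (the enantiomer whose salt with the wanted acid is the less soluble) gives 1-phenylethanaminium 2-[(1S,2R)-2-(2-methoxy-2-oxoethyl)-2-methyl-3-oxocyclohexyl]-2-methylpropanoate F2. Liberation of the acid (aq. KHSO4) and O-benzylation (BnBr, K2CO3, DMF) come back to the route at 9.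

Step 9 is at risk because the Lewis-acidic cobalt and the fluoride released from the oxidant may open the oxirane that sits next to the reacting carbinol. The fallback sets out from 17. Intramolecular alkoxymercuration with Hg(OCOCF3)2 (THF, 0 °C; then aq. NaCl) gives the organomercurial benzyl 2-[(2R,4aS,5R,6S,8aS)-8a-[(chloromercurio)methyl]-5-(2-methoxy-2-oxoethyl)-2,5-dimethyl-2-[(2S)-oxiran-2-yl]octahydro-2H-chromen-6-yl]-2-methylpropanoate F5. Reductive demercuration (NaBH4, aq. NaOH, 0 °C) comes back to the route at 18.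

Further compounds
F1 | step 2 | rac-2-[(1S*,2R*)-2-(2-methoxy-2-oxoethyl)-2-methyl-3-oxocyclohexyl]-2-methylpropanoic acid (racemate, one enantiomer drawn) | CC(C)(C(=O)O)[C@H]1CCCC(=O)[C@]1(C)CC(=O)OC
F2 | step 2 | 1-phenylethanaminium 2-[(1S,2R)-2-(2-methoxy-2-oxoethyl)-2-methyl-3-oxocyclohexyl]-2-methylpropanoate (the amine, a single enantiomer, is written and drawn without its configuration) | CC(C)(C(=O)[O-])[C@H]1CCCC(=O)[C@]1(C)CC(=O)OC.CC([NH3+])c1ccccc1
F3 | step 6 | benzyl 2-[(1S,2R)-2-(2-methoxy-2-oxoethyl)-2-methyl-3-methylidene-4-oxocyclohexyl]-2-methylpropanoate | CC(C)(C(=O)OCc1ccccc1)[C@H]1CCC(=O)C(=C)[C@]1(C)CC(=O)OC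
F4 | step 6 | chloro{1-[(2S)-oxiran-2-yl]ethenolato}zinc | C=C(O[Zn]Cl)[C@@H]1CO1
F5 | step 9 | benzyl 2-[(2R,4aS,5R,6S,8aS)-8a-[(chloromercurio)methyl]-5-(2-methoxy-2-oxoethyl)-2,5-dimethyl-2-[(2S)-oxiran-2-yl]octahydro-2H-chromen-6-yl]-2-methylpropanoate | CC(C)(C(=O)OCc1ccccc1)[C@H]1CC[C@]2(C[Hg]Cl)O[C@@](C)([C@@H]3CO3)CC[C@H]2[C@]1(C)CC(=O)OC
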